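**Retrosynthetic overview** (ring A = the fully substituted benzene ring, ring B = the 4-hydroxyphenyl ring)
1. 10 ⇒ 8 + 9: the prenyl group goes on last, by Friedel–Crafts C-prenylation at C8, the only free carbon of ring A.
2. 8 ⇒ 4 + 5: the pyran ring is annulated onto C3/O4 of ketone 4 through a dearomatised o-quinone methide that closes by oxa-6π electrocyclisation.
3. 4 ⇒ 1 + 2: key step, a protecting-group-free Houben–Hoesch acylation at the off-axis carbon C4 of mirror-symmetric 5-methoxyresorcinol; breaking the symmetry of 1 sets the OMe/OH/acyl pattern of ring A in one operation.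
4. Ring order: rings A and B are bought as benzenes; the pyran ring is the only ring formed (step 2).

Assumption: the target has no stereocentre and no stereogenic double bond, so it is a single achiral compound and no stereocontrol is needed.

**Step 1**
Reactants: 1 5-methoxybenzene-1,3-diol; 2 (4-hydroxyphenyl)acetonitrile
Product: 4 1-(2,4-dihydroxy-6-methoxyphenyl)-2-(4-hydroxyphenyl)ethan-1-one, via ketiminium chloride 3 (not isolated)
Conditions: HCl (g), ZnCl2 (0.3 equiv), Et2O, 0 °C, 24 h; then H2O, 100 °C, 1 h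
Reagents that add atoms: water, O
Why: Houben–Hoesch acylation in which the HCl/ZnCl2-activated nitrile attacks C4 (equivalent to C6) of 1, a position para to a free hydroxyl that is favoured statistically (two sites to one) and electronically over the on-axis C2, so the mirror symmetry of 1 is broken and the 2-OH/4-OH/6-OMe pattern is fixed at once, after which water hydrolyses ketiminium salt 3 to ketone 4 (the minor symmetric 2,6-dihydroxy-4-methoxy isomer is removed by crystallisation or chromatography).

**Step 2**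
Reactants: 4 1-(2,4-dihydroxy-6-methoxyphenyl)-2-(4-hydroxyphenyl)ethan-1-one; 5 3-methylbut-2-enal
Product: 8 1-(5-hydroxy-7-methoxy-2,2-dimethyl-2H-chromen-6-yl)-2-(4-hydroxyphenyl)ethan-1-one, via benzylic carbinol 6 (not isolated), via o-quinone methide 7 (not isolated)
Conditions: pyridine, 120 °C (sealed tube), 16 h
Reagents that add atoms: none
Why: Formal [3+3] chromene annulation (Knoevenagel-type condensation then oxa-6π electrocyclisation): C3 of 4, the carbon between the two free hydroxyls, adds to the aldehyde to give carbinol 6, loss of water gives the dearomatised o-quinone methide 7, and ring closure through the non-chelated 4-oxygen restores aromaticity while keeping the hydrogen-bonded OH···O=C chelate.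

**Step 3**
Reactants: 8 1-(5-hydroxy-7-methoxy-2,2-dimethyl-2H-chromen-6-yl)-2-(4-hydroxyphenyl)ethan-1-one; 9 2-methylbut-3-en-2-ol
Product: 10 1-[5-hydroxy-7-methoxy-2,2-dimethyl-8-(3-methylbut-2-en-1-yl)-2H-chromen-6-yl]-2-(4-hydroxyphenyl)ethan-1-one
Conditions: BF3·OEt2 (0.3 equiv), 1,4-dioxane, 20 °C, 6 h
Reagents that add atoms: none
Why: Friedel–Crafts C-prenylation in which the dimethylallyl cation from 9 is captured at its primary terminus by C8, the only unsubstituted carbon of ring A and one activated by the para 5-OH and two ortho oxygens, while mono-phenolic ring B is much less nucleophilic and the new prenyl group has no free ortho hydroxyl to cyclise onto.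

**Compound list**
1 | 5-methoxybenzene-1,3-diol | COc1cc(O)cc(O)c1 | starting material
2 | (4-hydroxyphenyl)acetonitrile | N#CCc1ccc(O)cc1 | starting material
3 | 1-(2,4-dihydroxy-6-methoxyphenyl)-2-(4-hydroxyphenyl)ethan-1-iminium chloride (not isolated) | COc1cc(O)cc(O)c1C(=[NH2+])Cc1ccc(O)cc1.[Cl-] | intermediate
4 | 1-(2,4-dihydroxy-6-methoxyphenyl)-2-(4-hydroxyphenyl)ethan-1-one | COc1cc(O)cc(O)c1C(=O)Cc1ccc(O)cc1 | intermediate
5 | 3-methylbut-2-enal | CC(C)=CC=O | starting material
6 | 1-[2,4-dihydroxy-3-(1-hydroxy-3-methylbut-2-en-1-yl)-6-methoxyphenyl]-2-(4-hydroxyphenyl)ethan-1-one (racemic, not isolated; the carbinol centre is lost on dehydration) | COc1cc(O)c(C(O)C=C(C)C)c(O)c1C(=O)Cc1ccc(O)cc1 | intermediate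
7 | (2Z)-3-hydroxy-4-[(4-hydroxyphenyl)acetyl]-5-methoxy-2-(3-methylbut-2-en-1-ylidene)cyclohexa-3,5-dien-1-one (not isolated) | O=C1C=C(OC)C(C(=O)Cc2ccc(O)cc2)=C(O)/C1=C/C=C(C)C | intermediate
8 | 1-(5-hydroxy-7-methoxy-2,2-dimethyl-2H-chromen-6-yl)-2-(4-hydroxyphenyl)ethan-1-one | COc1cc2c(C=CC(C)(C)O2)c(O)c1C(=O)Cc1ccc(O)cc1 | intermediate
9 | 2-methylbut-3-en-2-ol | CC(C)(O)C=C | starting material
10 | 1-[5-hydroxy-7-methoxy-2,2-dimethyl-8-(3-methylbut-2-en-1-yl)-2H-chromen-6-yl]-2-(4-hydroxyphenyl)ethan-1-one | COc1c(CC=C(C)C)c2c(c(O)c1C(=O)Cc1ccc(O)cc1)C=CC(C)(C)O2 | target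

**Totals**
Total step count: 3. Longest linear sequence: 3 (1 → 4 → 8 → 10).

**Steps most likely to fail, in order of risk**

Step 3 (highest risk). The allyl cation can also attack the electron-rich C3=C4 double bond of the chromene or ring B, and the Lewis acid can oligomerise the chromene. The fallback replaces the carbocation by a cross-coupling and sets out from 8. Iodination of 8 with N-iodosuccinimide (1.0 equiv, MeCN, 0 °C) at the same unique ring A position gives 1-(5-hydroxy-8-iodo-7-methoxy-2,2-dimethyl-2H-chromen-6-yl)-2-(4-hydroxyphenyl)ethan-1-one F1. Stille coupling of F1 with tributyl(3-methylbut-2-en-1-yl)stannane (Pd(PPh3)4, CuI, DMF, 80 °C) then forms the C8–CH2 bond and comes back to the route at 10.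

Step 1. The nitrile may attack C2 of 1 to a larger extent than expected, giving mostly the symmetric 2,6-dihydroxy-4-methoxy ketone. The fallback breaks the symmetry by chelation-controlled protection instead of by the acylation and sets out from 2.
- Hoesch reaction of 2 with bought benzene-1,3,5-triol F2, whose three ring positions are equivalent (HCl, ZnCl2, Et2O, 0 °C; then H2O, 100 °C), passes through 1-(2,4,6-trihydroxyphenyl)-2-(4-hydroxyphenyl)ethan-1-iminium chloride F3, hydrolysed in the same flask, to 1-(2,4,6-trihydroxyphenyl)-2-(4-hydroxyphenyl)ethan-1-one F4.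
- Chloromethyl methyl ether (3.3 equiv, iPr2NEt, CH2Cl2, 0 °C) protects every hydroxyl except the one ortho hydroxyl held in the carbonyl chelate, giving 1-[2-hydroxy-4,6-bis(methoxymethoxy)phenyl]-2-[4-(methoxymethoxy)phenyl]ethan-1-one F5.
- Dimethyl sulfate (K2CO3, acetone, reflux) methylates that last hydroxyl to 1-[2-methoxy-4,6-bis(methoxymethoxy)phenyl]-2-[4-(methoxymethoxy)phenyl]ethan-1-one F6.
- HCl in MeOH at 50 °C removes the three acetal groups and comes back to the route at 4.

Step 2. The enal may condense at C5 (giving the 7-hydroxy-5-methoxy isomer) or at the benzylic CH2 of the ketone. The fallback uses a sigmatropic route instead of the condensation and sets out from 4. Alkylation of the most acidic, non-chelated 4-OH with 3-chloro-3-methylbut-1-yne (K2CO3, KI, CuI cat., acetone, 50 °C) gives 1-{2-hydroxy-6-methoxy-4-[(2-methylbut-3-yn-2-yl)oxy]phenyl}-2-(4-hydroxyphenyl)ethan-1-one F7. Heating F7 (N,N-diethylaniline, 190 °C) triggers an aromatic propargyl Claisen rearrangement, expected to go to C3 next to the chelated hydroxyl, followed by a [1,5]-hydrogen shift and oxa-6π closure, and comes back to the route at 8. The direction of this Claisen step (C3 versus C5) is itself not certain.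

**Further compounds**
F1 | step 3 | 1-(5-hydroxy-8-iodo-7-methoxy-2,2-dimethyl-2H-chromen-6-yl)-2-(4-hydroxyphenyl)ethan-1-one | COc1c(I)c2c(c(O)c1C(=O)Cc1ccc(O)cc1)C=CC(C)(C)O2
F2 | step 1 | benzene-1,3,5-triol | Oc1cc(O)cc(O)c1
F3 | step 1 | 1-(2,4,6-trihydroxyphenyl)-2-(4-hydroxyphenyl)ethan-1-iminium chloride | [NH2+]=C(Cc1ccc(O)cc1)c1c(O)cc(O)cc1O.[Cl-]
F4 | step 1 | 1-(2,4,6-trihydroxyphenyl)-2-(4-hydroxyphenyl)ethan-1-one | O=C(Cc1ccc(O)cc1)c1c(O)cc(O)cc1O
F5 | step 1 | 1-[2-hydroxy-4,6-bis(methoxymethoxy)phenyl]-2-[4-(methoxymethoxy)phenyl]ethan-1-one | COCOc1ccc(CC(=O)c2c(O)cc(OCOC)cc2OCOC)cc1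
F6 | step 1 | 1-[2-methoxy-4,6-bis(methoxymethoxy)phenyl]-2-[4-(methoxymethoxy)phenyl]ethan-1-one | COCOc1ccc(CC(=O)c2c(OC)cc(OCOC)cc2OCOC)cc1
F7 | step 2 | 1-{2-hydroxy-6-methoxy-4-[(2-methylbut-3-yn-2-yl)oxy]phenyl}-2-(4-hydroxyphenyl)ethan-1-one | COc1cc(OC(C)(C)C#C)cc(O)c1C(=O)Cc1ccc(O)cc1
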